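Readings and results were computed on assumed constants.

A closed stirred flask of D, J and X makes G within the first hour and then loses it; the same charge now goes into the set-ups below.

| setting | summer | noon | winter | spring | theta | zeta | beta | eta |
|---|---|---|---|---|---|---|---|---|
| D | 0.16 M | 0.16 M | 0.16 M | 0.16 M | 0.16 M | 0.16 M | 0.16 M | 0.16 M (fed, over 4.80 h) |
| J | 0.24 M | 0.12 M | 0.18 M | 0.24 M | 0.240 M | 0.240 M (fed, over 4.80 h) | 0.240 M | 0.240 M |
| X | 0.80 M | 0.80 M | 0.80 M | 1.6 M | 0.800 M | 0.800 M | 0.800 M | 0.800 M |
| remark | run made earlier | run made earlier | run made earlier | run made earlier | a closed flask charged with all of it at once and left for 6.0 h | all but J at the start; J goes in evenly over 4.80 h, the run ends at 6.0 h | one stirred flow tank at steady state, fed with the mixture as stated, mean residence time 6.0 h | all but D at the start; D goes in evenly over 4.80 h, the run ends at 6.0 h |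
| time |  |  |  |  | 6.0 h | 6.0 h |  | 6.0 h |

| run | time / h | G / % | D / % |
|---|---|---|---|
| summer | 0.500 | 34.2 | 59.8 |
| summer | 1.00 | 35.6 | 60.8 |
| summer | 1.50 | 35.2 | 63.3 |
| summer | 2.00 | 34.2 | 65.3 |
| summer | 2.50 | 30.9 | 67.6 |
| summer | 3.00 | 28.5 | 69.1 |
| summer | 4.00 | 25.0 | 71.6 |
| noon | 0.250 | 18.1 | 81.1 |
| noon | 0.417 | 21.4 | 76.0 |
| noon | 0.667 | 23.4 | 73.8 |
| noon | 1.00 | 26.0 | 73.1 |
| noon | 1.50 | 24.8 | 72.6 |
| noon | 2.50 | 24.2 | 74.7 |
| noon | 4.00 | 18.4 | 78.4 |
| winter | 0.250 | 24.6 | 75.2 |
| winter | 0.417 | 30.0 | 69.1 |
| winter | 0.667 | 33.1 | 66.0 |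
| winter | 1.00 | 31.7 | 63.6 |
| winter | 1.50 | 32.6 | 65.0 |
| winter | 2.50 | 28.5 | 71.8 |
| winter | 4.00 | 23.5 | 75.0 |
| spring | 0.667 | 30.3 | 66.2 |
| spring | 1.33 | 27.6 | 71.2 |
| spring | 2.00 | 25.1 | 75.0 |
| spring | 3.00 | 16.3 | 81.0 |
| spring | 4.00 | 16.1 | 82.5 |

(standard deviation of a reading: 1 percentage point)

- the stated concentrations are those of everything mixed, before any reaction; amounts are the same in each set-up
- on the list of suspects stand: D + J <-> X + G; G + J <-> X + E; J -> Z; 2 J -> Q
- the feed brings no volume worth counting
- the earlier runs were made in a closed, stirred flask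

- the set-up with the highest amount of G at the outlet or at the end, in percent of the D put in ("none" if the first two lie within 2 percentage points) (theta / zeta / beta / eta / none)
- amount of G at the outlet or at the end, in percent of the D put in, theta
- amount of G at the outlet or at the end, in percent of the D put in, zeta
- amount of G at the outlet or at the end, in percent of the D put in, beta
- amount of G at the outlet or at the end, in percent of the D put in, eta

If the first suspect stays near balance, D/G, which I call the odds, goes as [X]/[J], so the odds show how much J has gone. In the summer run they rise from 1.71 at 1.00 h to 2.86 at 4.00 h. That gain per hour, the climb, is 0.385 /h, and the line run back to time zero starts at 1.32.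

Two chemists disagree about this line. The first says J dies by age. Theta's J ages 6.0 h, which gives odds of 3.63; with G and D together at 96.6 %, as in summer's last reading, G is 20.8 %. Zeta's J, fed evenly, has a mean age of 3.60 h, so its odds are 2.71 and G is 26.0 %. Eta's J ages like theta's, so she gives eta 20.8 % as well.

The second says J dies by crowding, a second-order loss. Noon starts with less J and stands at odds of 2.81 at 1.00 h. Age predicts a climb in proportion, 0.633 /h, but noon reads less than that, 0.483 /h. Given the scatter, that is a lean and no proof. He puts her zeta figure back in: J that thin should climb more slowly, so he expects zeta to end above 26.0 %. Eta's J stands crowded before D arrives, so he expects eta to end below theta.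

I side with him: theta near 20.8 %, zeta above 26.0 %, eta below theta.

The forecast, holding that “feeding keeps J low, so less is wasted”, gives theta 21 %, zeta 31 %, beta 28 %, eta 17 %, and names zeta best.

    D + J ⇌ X + G (K = 9.30, k = 10.0 /M/h)
    G + J ⇌ X + E (K = 1.90, k = 2.10 /M/h)
    J → Z (k = 0.150 /h)
    2 J → Q (k = 4.10 /M/h)

The flask gives theta 20.7 %, zeta 32.3 %, beta 28.5 %, eta 11.3 %, so zeta leads. Theta ends at odds of 3.76, close to the line's 3.63, while zeta ends at 1.99, under the aged 2.71. The age view has its region below [J] = 0.0183 M, where J → Z takes more J than the pairing to Q does; zeta's peak of 0.0616 M stands above that, and eta's is 0.240 M. The reverse step, X + G to D + J, may be called the main reason zeta's G stays low: with that step taken away, zeta ends at 79.4 % instead of 32.3 %.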